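**Retrosynthetic overview**

1. All four benzene rings are bought ready-made in 2,4-dihydroxyacetophenone (1) and 4-hydroxybenzaldehyde (2); no ring is formed anywhere in the route.
2. Enone disconnection (made first): Claisen–Schmidt union of 1 and 2 through aldol 3 gives isoliquiritigenin (4) and sets the E alkene.
3. Key disconnection (made last): the biaryl bond C3 (ring B)–C5' (ring A'); the target is the dehydrodimer of 4. The ring B phenol of one molecule of 4 becomes the aryloxy-λ3-iodane 5, a phenoxenium (aromatic enolonium) equivalent that is electrophilic at C3. C5' of a second molecule of 4 attacks it, and dienone 6 tautomerises to rhuschalcone VI (7).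
4. Both carbons joined are natively nucleophilic (each ortho to a phenol OH); the oxidant inverts the polarity of one. Two steps, no protecting groups.

Assumption: 7 has no stereocentre and its biaryl axis (only two ortho OH groups) rotates freely, so the only stereochemistry to control is the E geometry of both alkenes.

**Route**

Step 1
Reactants: 1 2,4-dihydroxyacetophenone; 2 4-hydroxybenzaldehyde
Product: 4 isoliquiritigenin, via aldol adduct 3 (not isolated)
Conditions: KOH (60% aq., 12 equiv), EtOH, 0 °C → rt, 48 h, dark; then 2 M HCl, 0 °C, to pH 3
Reagents that add atoms: none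
Why: Claisen–Schmidt (crossed aldol) condensation: only 1 can enolise and 2 is a non-enolisable aldehyde, so a single aldol 3 forms (its carbinol stereocentre is racemic and is erased), and E1cB dehydration under thermodynamic control gives only the E enone, while the fully ionised phenoxides hold the product back from oxa-Michael closure to the flavanone until the cold acid quench.

Step 2
Reactants: 4 isoliquiritigenin (two molecules: one is oxidised at ring B, the other acts as the carbon nucleophile at C5' of ring A)
Product: 7 rhuschalcone VI, via aryloxyiodane 5 (not isolated), via cyclohexadienone 6 (not isolated)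
Conditions: PhI(OAc)2 (0.40 equiv, added over 2 h), (CF3)2CHOH (0.05 M), 0 °C, dark; unreacted 4 recovered and recycled
Reagents that add atoms: none
Why: Proposed new method: ligand exchange at trivalent iodine is productive only at the ring B phenol (the 2'-OH is locked in a hydrogen bond to the ketone and the 4'-OH is para-acyl deactivated, so their iodanes cannot ionise and revert), giving 5, an aromatic enolonium whose ortho carbon C3 is electrophilic (the para carbon is substituted and the exocyclic alpha carbon would be an alpha-keto cation); in the non-nucleophilic, cation-stabilising fluoroalcohol it is attacked by the most nucleophilic carbon present, C5' of ring A of unoxidised 4 (ortho to 4'-OH, para to 2'-OH, only meta to the acyl group, less hindered than C3'), with phenol oxygens muted by hydrogen bonding so that C–C and not C–O coupling results, PhI and AcOH leave, and dienone 6 tautomerises to the 2,2'-biphenol 7 without creating a stereocentre or touching the E alkenes; sub-stoichiometric oxidant keeps 4 in excess over 7 to limit trimers and over-oxidation; the closest known reaction types are the PhI(OAc)2-mediated dehydrogenative phenol–arene and phenol–phenol cross-couplings in fluoroalcohols (oxidative phenol coupling), the enolonium alpha-arylation of ketones, and the oxidative coupling of apigenin to biflavones linked from ring B to ring A.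

**Compound list**

1 | 2,4-dihydroxyacetophenone, 1-(2,4-dihydroxyphenyl)ethan-1-one | CC(=O)c1ccc(O)cc1O | starting material
2 | 4-hydroxybenzaldehyde | O=Cc1ccc(O)cc1 | starting material
3 | aldol adduct, racemic 1-(2,4-dihydroxyphenyl)-3-hydroxy-3-(4-hydroxyphenyl)propan-1-one (present as its potassium phenoxides) | O=C(CC(O)c1ccc(O)cc1)c1ccc(O)cc1O | intermediate
4 | isoliquiritigenin, (E)-1-(2,4-dihydroxyphenyl)-3-(4-hydroxyphenyl)prop-2-en-1-one | O=C(/C=C/c1ccc(O)cc1)c1ccc(O)cc1O | intermediate
5 | aryloxyiodane, acetoxy(phenyl)-λ3-iodanyl ether of the ring B phenol of 4: acetoxy{4-[(E)-3-(2,4-dihydroxyphenyl)-3-oxoprop-1-enyl]phenoxy}(phenyl)-λ3-iodane | O=C(/C=C/c1ccc(OI(OC(C)=O)c2ccccc2)cc1)c1ccc(O)cc1O | intermediate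
6 | cyclohexadienone, racemic keto tautomer of 7: 4-[(E)-3-(2,4-dihydroxyphenyl)-3-oxoprop-1-enyl]-6-{2,4-dihydroxy-5-[(E)-3-(4-hydroxyphenyl)prop-2-enoyl]phenyl}cyclohexa-2,4-dien-1-one | O=C(/C=C/C1=CC(c2cc(C(=O)/C=C/c3ccc(O)cc3)c(O)cc2O)C(=O)C=C1)c1ccc(O)cc1O | intermediate
7 | rhuschalcone VI, (E)-1-(2,4-dihydroxyphenyl)-3-[3-{2,4-dihydroxy-5-[(E)-3-(4-hydroxyphenyl)prop-2-enoyl]phenyl}-4-hydroxyphenyl]prop-2-en-1-one | O=C(/C=C/c1ccc(O)c(-c2cc(C(=O)/C=C/c3ccc(O)cc3)c(O)cc2O)c1)c1ccc(O)cc1O | target

**Totals and risk**

Total step count: 2. Longest linear sequence: 2 (4 is used twice in step 2).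

The route has only two steps, so both are ranked.

First, step 2. Possible failures are diaryl ether formation, coupling of ring B to ring B, chain extension to trimers, further oxidation of the new 2,2'-biphenol, and attack at the enone. Fallback, setting out from 4 and coming back at 7: one chalcone is no longer asked to play both roles. Instead, 4 (limiting) is coupled with a five-fold excess of the non-oxidisable nucleophile 1 under the same aryloxy-λ3-iodane activation (PhI(OAc)2 1.0 equiv, (CF3)2CHOH, 0 °C). C5 of 1 then outcompetes every chalcone-derived nucleophile statistically, and the only remaining self-coupling channel of 4 still gives 7. The product is the acetyl biaryl chalcone (E)-3-[3-(5-acetyl-2,4-dihydroxyphenyl)-4-hydroxyphenyl]-1-(2,4-dihydroxyphenyl)prop-2-en-1-one F1. A second Claisen–Schmidt condensation of F1 with 2 (3 equiv, KOH aq., EtOH, rt) then builds the second E enone and returns to the route at 7.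

Second, step 1. The phenoxide of 2 is a poor electrophile, so conversion can stall, and the acid quench can cyclise some product to the flavanone. Fallback, setting out from 1 and 2 and coming back at 4: the acidic phenols are masked before the condensation. MOMCl with K2CO3 in acetone converts 1 into 2-hydroxy-4-(methoxymethoxy)acetophenone F2 (the chelated 2-OH stays free) and 2 into 4-(methoxymethoxy)benzaldehyde F3. Condensation of F2 with F3 (KOH aq., EtOH, rt) is then fast and gives the bis-MOM chalcone (E)-1-[2-hydroxy-4-(methoxymethoxy)phenyl]-3-[4-(methoxymethoxy)phenyl]prop-2-en-1-one F4. Brief treatment of F4 with 3 M HCl in MeOH at 50 °C removes both acetals and returns to the route at 4.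

**Further compounds**

F1 | step 2 | (E)-3-[3-(5-acetyl-2,4-dihydroxyphenyl)-4-hydroxyphenyl]-1-(2,4-dihydroxyphenyl)prop-2-en-1-one | CC(=O)c1cc(-c2cc(/C=C/C(=O)c3ccc(O)cc3O)ccc2O)c(O)cc1O
F2 | step 1 | 2-hydroxy-4-(methoxymethoxy)acetophenone | CC(=O)c1ccc(OCOC)cc1O
F3 | step 1 | 4-(methoxymethoxy)benzaldehyde | O=Cc1ccc(OCOC)cc1
F4 | step 1 | (E)-1-[2-hydroxy-4-(methoxymethoxy)phenyl]-3-[4-(methoxymethoxy)phenyl]prop-2-en-1-one | O=C(/C=C/c1ccc(OCOC)cc1)c1ccc(OCOC)cc1O
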